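- Friday's flask holds the same charges as the south-west run, 0.050 M of electrophile and 0.100 M of nucleophile, but it stands warmer, at 100 °C against 95 °C, and runs longer, to 2.5 min against a last reading at 90.0 s, so I start from what the two share.

| setting | south-west | north-east | south | north | Tuesday's | Wednesday's | Friday's | Thursday's | Sunday's |
|---|---|---|---|---|---|---|---|---|---|
| electrophile | 0.050 M | 0.070 M | 0.11 M | 0.050 M | 0.050 M (fed, over 2.0 min) | 0.050 M | 0.050 M | 0.050 M | 0.050 M |
| nucleophile | 0.10 M | 0.10 M | 0.10 M | 0.050 M | 0.100 M | 0.100 M | 0.100 M | 0.100 M (fed, over 2.0 min) | 0.100 M (in portions, 2, over 2.0 min) |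
| temperature | 95 °C | 106 °C | 95 °C | 106 °C | 100 °C |  | 100 °C |  | 100 °C |
| remark | run made earlier | run made earlier | run made earlier | run made earlier | all else is in the flask from the start; the feed brings no volume worth counting | everything together at the start at 80 °C, warmed to 100 °C at 2.0 min | everything together at the start | the addition at 80 °C, then warmed to 100 °C; the feed brings no volume worth counting | first portion at the start, last at 2.0 min |
| time |  |  |  |  | 2.5 min | 2.5 min | 2.5 min | 2.5 min | 2.5 min |

| south-west: time / s | south-west: product / % | north-east: time / s | north-east: product / % | south: time / s | south: product / % | north: time / s | north: product / % |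
|---|---|---|---|---|---|---|---|
| 20.0 | 29 | 10.0 | 27 | 10.0 | 15 | 25.0 | 25 |
| 40.0 | 41 | 30.0 | 41 | 20.0 | 25 | 50.0 | 30 |
| 50.0 | 43 | 60.0 | 49 | 30.0 | 27 | 80.0 | 38 |
| 80.0 | 50 | 80.0 | 48 | 60.0 | 32 | 90.0 | 37 |
| 90.0 | 51 | 120 | 48 | 120 | 35 | 120 | 37 |

(scatter of a reading: 1.5 percentage points)

- what may be going on: electrophile + nucleophile <-> acid set free + product; nucleophile + acid set free <-> protonated nucleophile; 2 nucleophile -> homo dimer; electrophile <-> dormant form

* which flask leads in amount of product, in percent of the electrophile charged ("all alike" within 1.5 percentage points) (Tuesday's / Wednesday's / Friday's / Thursday's / Sunday's / all alike)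
* how much product is there at the end, in percent of the electrophile charged: Tuesday's
* how much product is there at the end, in percent of the electrophile charged: Wednesday's
* how much product is there at the end, in percent of the electrophile charged: Friday's
* how much product is there at the end, in percent of the electrophile charged: Thursday's
* how much product is there at the end, in percent of the electrophile charged: Sunday's

- If each acid set free goes onto a second nucleophile as protonated nucleophile, every product costs two nucleophiles, so I reckon limiting reagent at that price: the nucleophile ceiling, the nucleophile charge over 2 times the electrophile charge, is 100% for Friday's flask and for the south-west run alike.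
- The last readings reach a share of their own ceilings that climbs with electrophile per nucleophile, though the temperatures are mixed: 51.0% at a ratio of 0.500 in the south-west run, 67.2% at 0.700 in the north-east run, 74.0% at 1.00 in the north run and 77.0% at 1.10 in the south run; I read the missing nucleophile as homo dimer.
- So Friday's flask, at the south-west ratio, should end near the south-west share, but that run still climbed 8 percentage points after 50.0 s, and I add half of that climb for the longer time, which gives my own 55.0%.
- The forecast, which holds that “Each product ties up two nucleophiles”, puts Friday's first, with 54% there, 52% for Sunday's, 50% for Wednesday's, 46% for Thursday's and 30% for Tuesday's.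
- Friday's flask ends at 58.1% and leads, with Sunday's at 50.0%, Wednesday's at 49.6%, Thursday's at 48.9% and Tuesday's at 31.4%, and the forecast's leader and figures stand within their tolerance. Left ten times as long, Friday's flask still gives 58.3%. Against the ceiling, the nucleophile of Friday's flask at 2.50 min divides into 58.1% billed to product at two each, 37.1% in homo dimer and 4.97% free, together 100% if the 1.57 × 10⁻⁴ M of acid set free, not on a nucleophile, is neglected, and the 15.8% of electrophile in the dormant form has no line in this nucleophile bill.

    electrophile + nucleophile ⇌ acid set free + product (K = 0.370, k = 0.340 L mol⁻¹ s⁻¹, Ea = 67.0 kJ mol⁻¹, ΔH = −12.0 kJ mol⁻¹)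
    nucleophile + acid set free ⇌ protonated nucleophile, settled at all times (K = 37000 L mol⁻¹, ΔH = −45.0 kJ mol⁻¹)
    2 nucleophile → homo dimer (k = 0.160 L mol⁻¹ s⁻¹, Ea = 54.0 kJ mol⁻¹)
    electrophile ⇌ dormant form (K = 1.00, k = 0.00340 s⁻¹, Ea = 113 kJ mol⁻¹, ΔH = −44.0 kJ mol⁻¹)
    (constants at 100 °C)

- A neighbour of Friday's flask with 0.20 M of electrophile has a ceiling of 25.0%, and its ratio of 2.00 lies beyond the south run's, so I expect a figure between that run's share of this ceiling, 19.2%, and the ceiling itself. It gives 22.2%, with 1.14% of its nucleophile free.

Readings and results are calculated on assumed constants; the scatter is artificial.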